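**Retrosynthetic overview**
- The target comes from its 5,7,4'-tri-O-benzyl ether by hydrogenolysis, so the three methyl ethers never meet a dealkylating reagent.
- Ring C (the pyranone) is the only ring built and is formed last, by iodine/DMSO oxidative cyclisation of a 2'-hydroxychalcone.
- The chalcone Cα–Cβ bond comes from an intermolecular Claisen–Schmidt aldol condensation of 4',6'-di-O-benzylphloroacetophenone (ring A) with 4-(benzyloxy)-2,3,5-trimethoxybenzaldehyde (ring B).
- The B-ring aldehyde comes from syringaldehyde: O-benzylation, bromination at C2, acetal protection, copper-catalysed exchange of bromide for methoxide.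
- Rings A and B are bought as arenes (phloroacetophenone, syringaldehyde).

Assumption: the target has no stereocentre and no stereogenic double bond, so it is achiral and the SMILES defines it fully; no enantiocontrol is needed.

**Route**

Step 1
Reactants: 1 syringaldehyde (4-hydroxy-3,5-dimethoxybenzaldehyde)
Product: 2 4-(benzyloxy)-3,5-dimethoxybenzaldehyde
Conditions: BnBr (1.2 equiv), K2CO3 (1.5 equiv), DMF, 60 °C
Reagents that add atoms: benzyl bromide BrCc1ccccc1
Why: Williamson ether synthesis; the acidic phenol para to the formyl group is deprotonated by carbonate and benzylated by SN2, giving a group that is later removed by hydrogenolysis without touching methyl ethers.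

Step 2
Reactants: 2 4-(benzyloxy)-3,5-dimethoxybenzaldehyde
Product: 3 4-(benzyloxy)-2-bromo-3,5-dimethoxybenzaldehyde
Conditions: NBS (1.1 equiv), DMF, rt to 50 °C, dark
Reagents that add atoms: N-bromosuccinimide O=C1CCC(=O)N1Br
Why: Electrophilic aromatic bromination; C2 and C6 are equivalent by symmetry and each is ortho/para to the two methoxy groups, so one regioisomer forms, and the formyl group prevents a second bromination.

Step 3
Reactants: 3 4-(benzyloxy)-2-bromo-3,5-dimethoxybenzaldehyde
Product: 4 2-(benzyloxy)-4-bromo-5-(dimethoxymethyl)-1,3-dimethoxybenzene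
Conditions: HC(OMe)3 (3 equiv), p-TsOH·H2O (2 mol %), MeOH, reflux; Et3N quench
Reagents that add atoms: trimethyl orthoformate COC(OC)OC; methanol CO
Why: Acid-catalysed acetalisation driven by the orthoformate as water scavenger; it masks the aldehyde against Cannizzaro/Tishchenko reactions in hot methoxide.

Step 4
Reactants: 4 2-(benzyloxy)-4-bromo-5-(dimethoxymethyl)-1,3-dimethoxybenzene
Product: 6 4-(benzyloxy)-2,3,5-trimethoxybenzaldehyde, via dimethyl acetal 5 (not isolated)
Conditions: NaOMe (25 wt % in MeOH, 5 equiv), CuBr (15 mol %), DMF, 110 °C, N2; then 2 M aq HCl, THF, rt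
Reagents that add atoms: sodium methoxide [Na+].[O-]C; water O
Why: Copper-catalysed Ullmann-type methoxylation of the aryl bromide (the same exchange used on 2-bromo-3,4,5-trimethoxytoluene), followed by mild acid hydrolysis of the acetal, which leaves the benzyl ether intact.

Step 5
Reactants: 7 2',4',6'-trihydroxyacetophenone (phloroacetophenone, sold as the monohydrate)
Product: 8 1-[2,4-bis(benzyloxy)-6-hydroxyphenyl]ethanone
Conditions: BnBr (2.05 equiv), K2CO3 (2.2 equiv), DMF, 0 °C to rt
Reagents that add atoms: benzyl bromide BrCc1ccccc1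
Why: Williamson ether synthesis; the hydroxyl that stays hydrogen-bonded to the ketone carbonyl is the least nucleophilic, so two equivalents of benzyl bromide leave exactly that chelated 2'-OH free.

Step 6
Reactants: 8 1-[2,4-bis(benzyloxy)-6-hydroxyphenyl]ethanone; 6 4-(benzyloxy)-2,3,5-trimethoxybenzaldehyde
Product: 10 (E)-1-[2,4-bis(benzyloxy)-6-hydroxyphenyl]-3-[4-(benzyloxy)-2,3,5-trimethoxyphenyl]prop-2-en-1-one, via aldol adduct 9 (not isolated)
Conditions: KOH (50 % aq, 10 equiv), EtOH/THF, rt, 48 h, N2; then cold 2 M HCl to pH 3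
Reagents that add atoms: none
Why: Claisen–Schmidt crossed aldol condensation; the methyl ketone enolate adds to the non-enolisable aldehyde and E1cB dehydration of the racemic β-hydroxy ketone gives the thermodynamically favoured (E)-enone, so no stereocentre remains.

Step 7
Reactants: 10 (E)-1-[2,4-bis(benzyloxy)-6-hydroxyphenyl]-3-[4-(benzyloxy)-2,3,5-trimethoxyphenyl]prop-2-en-1-one
Product: 13 5,7-bis(benzyloxy)-2-[4-(benzyloxy)-2,3,5-trimethoxyphenyl]-4H-chromen-4-one, via flavanone 11 (not isolated), via 3-iodoflavanone 12 (not isolated)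
Conditions: I2 (10 mol %), DMSO, 130 °C, 2–3 h; aq Na2S2O3 work-up
Reagents that add atoms: none
Why: Iodine/DMSO oxidative cyclisation; intramolecular oxa-Michael addition of the 2'-OH gives the flavanone, α-iodination and loss of HI give the flavone, and DMSO re-oxidises HI to iodine, so both transient stereocentres are destroyed.

Step 8
Reactants: 13 5,7-bis(benzyloxy)-2-[4-(benzyloxy)-2,3,5-trimethoxyphenyl]-4H-chromen-4-one
Product: 14 5,7-dihydroxy-2-(4-hydroxy-2,3,5-trimethoxyphenyl)-4H-chromen-4-one (5,7,4'-trihydroxy-2',3',5'-trimethoxyflavone)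
Conditions: H2 (1 atm), 10 % Pd/C, THF/MeOH 1:1, rt
Reagents that add atoms: none
Why: Catalytic hydrogenolysis cleaves the three benzylic C–O bonds, while aryl methyl ethers and the chromone C2=C3 bond (a vinylogous ester) are inert at 1 atm and room temperature.

**Compound list**
1 | syringaldehyde (4-hydroxy-3,5-dimethoxybenzaldehyde) | COc1cc(C=O)cc(OC)c1O | starting material
2 | 4-(benzyloxy)-3,5-dimethoxybenzaldehyde | COc1cc(C=O)cc(OC)c1OCc1ccccc1 | intermediate
3 | 4-(benzyloxy)-2-bromo-3,5-dimethoxybenzaldehyde | COc1cc(C=O)c(Br)c(OC)c1OCc1ccccc1 | intermediate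
4 | 2-(benzyloxy)-4-bromo-5-(dimethoxymethyl)-1,3-dimethoxybenzene (dimethyl acetal of 3) | COc1cc(C(OC)OC)c(Br)c(OC)c1OCc1ccccc1 | intermediate
5 | 2-(benzyloxy)-5-(dimethoxymethyl)-1,3,4-trimethoxybenzene (dimethyl acetal of 6; not isolated) | COc1cc(C(OC)OC)c(OC)c(OC)c1OCc1ccccc1 | intermediate
6 | 4-(benzyloxy)-2,3,5-trimethoxybenzaldehyde | COc1cc(C=O)c(OC)c(OC)c1OCc1ccccc1 | intermediate
7 | 2',4',6'-trihydroxyacetophenone (phloroacetophenone) | CC(=O)c1c(O)cc(O)cc1O | starting material
8 | 1-[2,4-bis(benzyloxy)-6-hydroxyphenyl]ethanone | CC(=O)c1c(O)cc(OCc2ccccc2)cc1OCc1ccccc1 | intermediate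
9 | 1-[2,4-bis(benzyloxy)-6-hydroxyphenyl]-3-[4-(benzyloxy)-2,3,5-trimethoxyphenyl]-3-hydroxypropan-1-one (aldol adduct; racemic; not isolated) | COc1cc(C(O)CC(=O)c2c(O)cc(OCc3ccccc3)cc2OCc2ccccc2)c(OC)c(OC)c1OCc1ccccc1 | intermediate
10 | (E)-1-[2,4-bis(benzyloxy)-6-hydroxyphenyl]-3-[4-(benzyloxy)-2,3,5-trimethoxyphenyl]prop-2-en-1-one (chalcone) | COc1cc(/C=C/C(=O)c2c(O)cc(OCc3ccccc3)cc2OCc2ccccc2)c(OC)c(OC)c1OCc1ccccc1 | intermediate
11 | 5,7-bis(benzyloxy)-2-[4-(benzyloxy)-2,3,5-trimethoxyphenyl]chroman-4-one (flavanone; racemic; not isolated) | COc1cc(C2CC(=O)c3c(OCc4ccccc4)cc(OCc4ccccc4)cc3O2)c(OC)c(OC)c1OCc1ccccc1 | intermediate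
12 | 5,7-bis(benzyloxy)-2-[4-(benzyloxy)-2,3,5-trimethoxyphenyl]-3-iodochroman-4-one (3-iodoflavanone; racemic diastereomer mixture; not isolated) | COc1cc(C2Oc3cc(OCc4ccccc4)cc(OCc4ccccc4)c3C(=O)C2I)c(OC)c(OC)c1OCc1ccccc1 | intermediate
13 | 5,7-bis(benzyloxy)-2-[4-(benzyloxy)-2,3,5-trimethoxyphenyl]-4H-chromen-4-one | COc1cc(-c2cc(=O)c3c(OCc4ccccc4)cc(OCc4ccccc4)cc3o2)c(OC)c(OC)c1OCc1ccccc1 | intermediate
14 | 5,7-dihydroxy-2-(4-hydroxy-2,3,5-trimethoxyphenyl)-4H-chromen-4-one (5,7,4'-trihydroxy-2',3',5'-trimethoxyflavone; achiral) | COc1cc(-c2cc(=O)c3c(O)cc(O)cc3o2)c(OC)c(OC)c1O | target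

**Summary**
Total step count: 8.
Longest linear sequence: 7 steps (1 → 2 → 3 → 4 → 6 → 10 → 13 → 14); the A-ring branch 7 → 8 is one step.

**Three steps most likely to fail, each with a fallback**

Step 4 (copper-catalysed methoxylation). The bromide is flanked by two ortho substituents on an electron-rich ring, so exchange may be slow or give hydrodebromination. The fallback sets out from 4 and splits the C–OMe bond formation into hydroxylation plus O-methylation. Palladium-catalysed hydroxylation (Pd2(dba)3, tBuXPhos, KOH, 1,4-dioxane/H2O, 100 °C) gives 3-(benzyloxy)-6-(dimethoxymethyl)-2,4-dimethoxyphenol F1. Methylation of this phenol (MeI, K2CO3, DMF, rt) gives the acetal 5, where the route is rejoined; 5 is hydrolysed with aqueous HCl/THF as in step 4 to give 6.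

Step 6 (Claisen–Schmidt condensation). Both partners are hindered and electron-rich, and the free 2'-phenoxide lowers the acidity of the methyl ketone, so conversion may stall or give chalcone/flavanone mixtures. The fallback sets out from 8 and removes the phenoxide problem by a change of protecting-group strategy. MOMCl/NaH in DMF at 0 °C gives 1-[2,4-bis(benzyloxy)-6-(methoxymethoxy)phenyl]ethanone F2. Its aldol condensation with 6 (KOH, EtOH/THF, rt) gives (E)-1-[2,4-bis(benzyloxy)-6-(methoxymethoxy)phenyl]-3-[4-(benzyloxy)-2,3,5-trimethoxyphenyl]prop-2-en-1-one F3. Methanolic HCl (3 M, MeOH/THF, 40 °C) removes the MOM group without touching the benzyl ethers and returns to the route at 10. Any flavanone 11 formed in the acid step is carried along, because step 7 oxidises it as well.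

Step 7 (iodine/DMSO cyclisation). The HI formed at 130 °C may cleave the peri 5-O-benzyl ether or iodinate the electron-rich A ring at C6/C8. Loss of the 5-benzyl group alone is harmless, since step 8 removes it anyway. The fallback sets out from 10 and separates ring closure from oxidation. NaOAc in refluxing EtOH isomerises the chalcone to the flavanone 11, which is isolated. DDQ (1.5–2 equiv) in refluxing 1,4-dioxane then dehydrogenates it by hydride abstraction to 13, where the route is rejoined. This detour makes no compound outside the list (F0).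

**Further compounds**
F1 | step 4 | 3-(benzyloxy)-6-(dimethoxymethyl)-2,4-dimethoxyphenol | COc1cc(C(OC)OC)c(O)c(OC)c1OCc1ccccc1
F2 | step 6 | 1-[2,4-bis(benzyloxy)-6-(methoxymethoxy)phenyl]ethanone | COCOc1cc(OCc2ccccc2)cc(OCc2ccccc2)c1C(C)=O
F3 | step 6 | (E)-1-[2,4-bis(benzyloxy)-6-(methoxymethoxy)phenyl]-3-[4-(benzyloxy)-2,3,5-trimethoxyphenyl]prop-2-en-1-one | COCOc1cc(OCc2ccccc2)cc(OCc2ccccc2)c1C(=O)/C=C/c1cc(OC)c(OCc2ccccc2)c(OC)c1OC
F0 | step 7 | none | none
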